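## Structural features

Diffractaic acid is a depside: two pentasubstituted benzene rings joined only by an aryl ester, in which the C7 carbonyl of ring A (2,4-dimethoxy-3,6-dimethylbenzoyl) is bonded to O4' of ring B (2'-hydroxy-3',6'-dimethylbenzoic acid). There are no stereocenters, so the problem is one of regiochemistry and functional-group compatibility. Both positions ortho to C7 are occupied (C2 OMe, C6 CH3), which makes the depside ester slow to form but also shields it once formed. Ring B has two oxygens, O2' and O4', and only O4' may carry the acyl group. The fragile parts are the C7–O4' aryl ester (hydroxide, alkoxides, strong nucleophiles) and the salicylic acid unit C1' CO2H / C2' OH, which decarboxylates on heating or in strong acid, so the free acid should be released last and under neutral conditions. The real difficulty is to place six different substituents on ring B and tell O4' from O2' without protecting-group traffic. The key step exploits the resorcylate pattern of ring B: C2' to C5' map onto a 1,1-dioxygenated 3-acyloxy-2-methylbutadiene and C6'/C1' onto a but-2-ynoate. Because O4' is an enol oxygen in that diene, ring A can be attached before ring B exists.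

## Logic of the disconnections

**14 to 13.** The bond cut is the O–CH2 bond of a benzyl ester at the C1' carboxyl. The free acid is the most labile function, and hydrogenolysis is neutral, so the C7–O4' ester and the aryl methyl ethers are left alone. Nothing is gained in skeleton, but the acid is absent from every earlier step. The forward step demands only that nothing else in 13 responds to hydrogen on palladium, which is the case.

**13 to 7 and 10.** The bonds cut are C5'–C6' and C1'–C2' of ring B, with C2' returned to the level of a mixed ketene acetal carbon. This retro-cycloaddition puts O4' on a diene as an enol ester, so the depside bond predates the ring, and the alkyne supplies the aromatic oxidation level without an oxidant. The gain is large: the hexasubstituted ring and the O2'/O4' question both disappear, leaving two open-chain pieces. The forward step must give one regioisomer, the diene in 7 must outlast the heating, and C2' must lose its methoxy group and not its silyloxy group.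

**10 to 8 and 9.** The bond cut is the acyl C–O bond of the ester. Both pieces are commercial. The forward esterification must not isomerize or add to the conjugated triple bond.

**7 to 6.** The bonds cut are the O–Si bond and, formally, the C–H bond at the carbon that becomes C5'. This returns the diene to a stable conjugated enol ester. The forward step needs deprotonation at that methyl group only, in a molecule that also holds an aryl enol ester and a benzylic methyl next to C7.

**6 to 3 and 4 (through 5).** The bond cut is C7–O4', made here as an enol ester bond. At this stage the enol oxygen is the only nucleophilic oxygen, so the regiochemical problem of depside formation does not arise. The forward step must acylate oxygen and not carbon, and must do so with a di-ortho-substituted acyl donor.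

**3 to 2 to 1.** The bonds cut are the carboxyl O–CH3 bond and the two aryl O–CH3 bonds. Compound 1 already contains every carbon of ring A in the right place. The forward steps must methylate a hydrogen-bonded phenol fully and then hydrolyse a hindered ester without harming the aryl ethers.

## Other disconnections considered

**Alternative 1:** The cut lies in a dihydro form of ring B, at C1'–C6' and C2'–C3'; the aromatic oxidation level and the depside bond are added afterwards.

- **Forward key step.** Dibenzyl malonate A2 and (E)-hex-4-en-3-one A3 would be combined with NaOCH2Ph. Michael addition sets C1'–C6', and Claisen closure of the ethyl ketone enolate onto one ester sets C2'–C3', giving the cyclic enolized dione A1. Acylation of A1 on O4' with 5, dehydrogenation of the ring and hydrogenolysis would follow, passing through 13.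
- **In its favour.** Both reagents are cheap. The annulation is a robust base-mediated condensation at moderate temperature. The substituent pattern follows from connectivity alone, and the two stereocenters of A1 are of no consequence because both become aromatic carbons.
- **Against it here.** A1 is a tautomeric 1,3-dione, so the acyl group must choose between O4' and O2'. The ring is two hydrogens short of aromatic, so an oxidant or a halogenation–elimination sequence must act on a molecule that contains an electron-rich ring A with a free C5–H, a benzyl ester and an enol ester. Enol esters of cyclic 1,3-diones are also prone to O-to-C acyl migration.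
- **Comparison.** On structure, both plans build ring B from two open-chain pieces and attach ring A through an enol oxygen. On mechanism, the ionic annulation is better precedented than a thermal cycloaddition with a β-substituted ynoate; on that point the alternative is the better plan. On step count it is the equal of the chosen plan. It is weaker in needing a redox adjustment and a regioselective acylation, both of which the alkyne and the pre-acylated diene make unnecessary.

**Alternative 2:** The cut removes ring A: C1–C6 by a retro-aldol disconnection and C7–O4' by reversal of an acylketene capture.

- **Forward key step.** The diketo-dioxinone A5 would be heated with the ring B phenol A6. Loss of acetone gives an acylketene that the C4' hydroxyl of A6 traps. Base and then acid in the same flask would fold the resulting triketo ester by aldol condensation, dehydration and enolization into the resorcylate A4. Both ring A phenols would then be methylated to A7, and hydrogenolysis of the two benzyl groups would give 14.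
- **In its favour.** The hindered depside ester forms under neutral thermal conditions by addition to a ketene, with no activated derivative of a di-ortho-substituted benzoic acid; on this point it is better than the acyl chloride chemistry of step 3. The annulation is biomimetic and regiochemically unambiguous. A4, with free phenols, would also serve for congeners with other O-alkylation patterns, a flexibility the chosen plan lacks.
- **Against it here.** Ring A is exactly the skeleton that 1 supplies ready-made. A5 needs several steps of its own. A6 needs ring B made and differentiated at O2', O4' and the carboxyl by protecting-group operations. Methylation of the hydrogen-bonded C2 phenol of A4 next to an aryl ester is a late-stage risk.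
- **Comparison.** On structure, both plans make one aromatic ring from acyclic precursors and fix the depside oxygen before that ring is aromatic. On mechanism, the low-temperature aldol cascade is at least the equal of the thermal cycloaddition in reliability. On step economy the alternative is clearly longer and needs two benzyl groups where the chosen plan needs one and no phenol protection.

**Alternative 3:** Ring A is again the ring made, cut at four bonds (C5–C6, C2–C3, C4–C5, C1–C2) into a mesaconate-derived diazoketone and an alkynyl ether.

- **Forward key step.** The diazoketone A9, whose ester oxygen is already O4' of ring B, would be irradiated with 1-methoxyprop-1-yne A10. Wolff rearrangement moves the alkenyl carbon C6 onto C5 and gives a vinylketene. A (2+2) addition with A10 joins the alkyne methyl carbon to the ketene carbonyl carbon C2 and the methoxy carbon to C5. Heating opens the cyclobutenone (four electrons) to a dienylketene that closes between C1 and C2 (six electrons) and tautomerizes to the phenol A8. O-Methylation of the C2 phenol to A7 and hydrogenolysis would finish.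
- **In its favour.** Four carbon–carbon bonds form in one operation. Every substituent of ring A is placed by connectivity. The polarity match between alkynyl ether and ketene secures regiochemistry as firmly as the diene/ynoate match does in the chosen plan (equal). C2 OH and C4 OMe emerge differentiated, which is better if the mono-methyl ether depside were also wanted.
- **Against it here.** That differentiation is not needed for this target and costs an extra methylation at a hindered, hydrogen-bonded phenol. A9 requires a diazoalkane or diazo transfer on an activated mesaconate half-ester, and it holds a diazo group and an electron-poor alkene in one molecule. Only the E alkene places the ester on the outside for the six-electron closure. The ester on the vinylketene lowers its reactivity in the (2+2) step. A10 is volatile and must be made, and A6 must be prepared with protecting groups as in alternative 2.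
- **Comparison.** On structure, the alternative builds the ring that can be bought and must obtain ring B elsewhere. On mechanism, a cascade of four pericyclic events through reactive intermediates stands against one cycloaddition plus an elimination. On step economy it is longer.

Key step: step 6

Assumption: the double-bond geometries of 6 (drawn E) and of the ketene acetal in 7 (drawn Z) are those expected to predominate; neither survives into ring B, so a mixture of isomers would serve equally.

## Route

Step 1
Reactants: 1 atraric acid (methyl 2,4-dihydroxy-3,6-dimethylbenzoate)
Product: 2 methyl 2,4-dimethoxy-3,6-dimethylbenzoate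
Conditions: MeI, K2CO3, DMF, 50 °C
Reagents that add atoms: iodomethane, CI
Why: Williamson ether synthesis on both phenoxides; the hydrogen-bonded, flanked C2 hydroxyl is the slow one, so excess iodomethane in warm DMF is used, and carbonate leaves the methyl ester untouched.

Step 2
Reactants: 2 methyl 2,4-dimethoxy-3,6-dimethylbenzoate
Product: 3 2,4-dimethoxy-3,6-dimethylbenzoic acid
Conditions: KOH, DMSO/H2O, 90 °C; then 1 M HCl, 0 °C
Reagents that add atoms: potassium hydroxide, [K+].[OH-]
Why: Saponification by acyl–oxygen cleavage; poorly solvated hydroxide in DMSO should overcome the di-ortho hindrance, the aryl methyl ethers are inert, and cold acidification avoids protodecarboxylation of the electron-rich acid.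

Step 3
Reactants: 3 2,4-dimethoxy-3,6-dimethylbenzoic acid; 4 methyl 2-methylacetoacetate (racemic)
Product: 6 methyl (2E)-3-[(2,4-dimethoxy-3,6-dimethylbenzoyl)oxy]-2-methylbut-2-enoate, via aroyl chloride 5 (not isolated)
Conditions: (COCl)2, DMF (cat.), CH2Cl2, 0 °C to rt; evaporate; then 4, Et3N, DMAP (cat.), MeCN, 0 °C to rt
Reagents that add atoms: none
Why: Oxalyl chloride with catalytic DMF converts 3 into 5 (it supplies the chlorine of 5), and the triethylammonium enolate of 4 is then acylated on oxygen, because the hindered, acylium-like chloride is a hard electrophile and the enolate carbon is fully substituted. The non-chelated enolate in a polar solvent should favour the E enol ester, in which the methyl to be deprotonated in step 4 lies cis to the ester carbonyl.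

Step 4
Reactants: 6 methyl (2E)-3-[(2,4-dimethoxy-3,6-dimethylbenzoyl)oxy]-2-methylbut-2-enoate
Product: 7 (3Z)-4-(tert-butyldimethylsilyloxy)-4-methoxy-3-methylbuta-1,3-dien-2-yl 2,4-dimethoxy-3,6-dimethylbenzoate
Conditions: TBSCl, DMPU, THF, −78 °C; add LiN(iPr)2; −78 °C to 0 °C; non-aqueous work-up
Reagents that add atoms: tert-butyldimethylsilyl chloride, CC(C)(C)[Si](C)(C)Cl
Why: Vinylogous (γ) deprotonation of the enoate gives the extended ester dienolate, which is silylated on oxygen as it forms; C2 has no hydrogen, so only the γ-methyl can be enolized, and the di-ortho-substituted aroyl ester is shielded from amide or enolate attack. The tert-butyldimethylsilyl group is chosen over a smaller silyl group so that the ketene acetal survives isolation and the heating of step 6.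

Step 5
Reactants: 8 but-2-ynoic acid; 9 benzyl alcohol
Product: 10 benzyl but-2-ynoate
Conditions: DCC, DMAP (cat.), CH2Cl2, 0 °C
Reagents that add atoms: none
Why: Steglich esterification; low temperature and a catalytic amount of DMAP limit conjugate addition to the ynoate and isomerization to the allenoate.

Step 6
Reactants: 7 (3Z)-4-(tert-butyldimethylsilyloxy)-4-methoxy-3-methylbuta-1,3-dien-2-yl 2,4-dimethoxy-3,6-dimethylbenzoate; 10 benzyl but-2-ynoate
Product: 13 benzyl diffractaate (benzyl 4-[(2,4-dimethoxy-3,6-dimethylbenzoyl)oxy]-2-hydroxy-3,6-dimethylbenzoate), via cycloadduct 11 (not isolated), via dienone 12 (not isolated)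
Conditions: 10 (excess), PhMe, 120 °C, sealed tube; then Bu4NF, AcOH, THF, 0 °C
Reagents that add atoms: none
Why: A normal-demand Diels–Alder reaction of the kind known for 1-alkoxy-1-silyloxy-3-oxygenated butadienes and alkynoates; only the weaker donor at C4' (aroyloxy for silyloxy) and the β-methyl of the dienophile depart from the usual case, hence the higher temperature and the excess of 10. The closure is concerted but asynchronous: the ketene acetal oxygens at C2' and the enol ester oxygen at C4' both raise the coefficient at the CH2 terminus C5', which bonds first to the β-carbon of the ynoate (C6'), and the C1'–C2' bond follows. Ring B is thus closed as a six-membered carbocycle in a single suprafacial (4+2) event, giving the 1,4-cyclohexadiene 11 with a mixed methyl silyl ketal at C2'. Buffered fluoride then cleaves the O–Si bond, the hemiketal oxide expels methoxide to give dienone 12, and 12 tautomerizes to the phenol, which is held by a hydrogen bond to the C1' ester. No stereocenter is created in 13; the ketal carbon of 11 is a transient racemic center, and the ketene acetal geometry of 7 is erased on aromatization. The step needs regioselectivity (C6' methyl next to C5', ester next to C2'), which the matched polarization of the two partners secures, and it needs loss of the methoxy group and not the silyloxy group from C2', which the fluoride-first cleavage secures. The C2' hydroxyl appears only after O4' is already acylated, so no choice between the two ring B oxygens has to be made.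

Step 7
Reactants: 13 benzyl diffractaate
Product: 14 diffractaic acid (4-[(2,4-dimethoxy-3,6-dimethylbenzoyl)oxy]-2-hydroxy-3,6-dimethylbenzoic acid)
Conditions: H2 (1 atm), 10% Pd/C, EtOAc, rt
Reagents that add atoms: none
Why: Hydrogenolysis of the benzylic C–O bond under neutral conditions; the aryl ester, the aryl methyl ethers and both arenes are inert, and the salicylic acid is never exposed to heat, acid or base.

## Compound list

1 | atraric acid (methyl 2,4-dihydroxy-3,6-dimethylbenzoate) | COC(=O)c1c(C)cc(O)c(C)c1O | starting material
2 | methyl 2,4-dimethoxy-3,6-dimethylbenzoate | COC(=O)c1c(C)cc(OC)c(C)c1OC | intermediate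
3 | 2,4-dimethoxy-3,6-dimethylbenzoic acid | OC(=O)c1c(C)cc(OC)c(C)c1OC | intermediate
4 | methyl 2-methylacetoacetate (methyl 2-methyl-3-oxobutanoate, racemic) | CC(=O)C(C)C(=O)OC | starting material
5 | 2,4-dimethoxy-3,6-dimethylbenzoyl chloride | ClC(=O)c1c(C)cc(OC)c(C)c1OC | intermediate (not isolated)
6 | methyl (2E)-3-[(2,4-dimethoxy-3,6-dimethylbenzoyl)oxy]-2-methylbut-2-enoate | COC(=O)/C(C)=C(\C)OC(=O)c1c(C)cc(OC)c(C)c1OC | intermediate
7 | (3Z)-4-(tert-butyldimethylsilyloxy)-4-methoxy-3-methylbuta-1,3-dien-2-yl 2,4-dimethoxy-3,6-dimethylbenzoate | C=C(OC(=O)c1c(C)cc(OC)c(C)c1OC)/C(C)=C(/OC)O[Si](C)(C)C(C)(C)C | intermediate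
8 | but-2-ynoic acid | CC#CC(=O)O | starting material
9 | benzyl alcohol | OCc1ccccc1 | starting material
10 | benzyl but-2-ynoate | CC#CC(=O)OCc1ccccc1 | intermediate
11 | benzyl 6-(tert-butyldimethylsilyloxy)-4-[(2,4-dimethoxy-3,6-dimethylbenzoyl)oxy]-6-methoxy-2,5-dimethylcyclohexa-1,4-diene-1-carboxylate (racemic) | COC1(O[Si](C)(C)C(C)(C)C)C(C)=C(OC(=O)c2c(C)cc(OC)c(C)c2OC)CC(C)=C1C(=O)OCc1ccccc1 | intermediate (not isolated)
12 | benzyl 4-[(2,4-dimethoxy-3,6-dimethylbenzoyl)oxy]-2,5-dimethyl-6-oxocyclohexa-1,4-diene-1-carboxylate | O=C1C(C)=C(OC(=O)c2c(C)cc(OC)c(C)c2OC)CC(C)=C1C(=O)OCc1ccccc1 | intermediate (not isolated)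
13 | benzyl diffractaate (benzyl 4-[(2,4-dimethoxy-3,6-dimethylbenzoyl)oxy]-2-hydroxy-3,6-dimethylbenzoate) | COc1cc(C)c(C(=O)Oc2cc(C)c(C(=O)OCc3ccccc3)c(O)c2C)c(OC)c1C | intermediate
14 | diffractaic acid | COc1cc(C)c(C(=O)Oc2cc(C)c(C(=O)O)c(O)c2C)c(OC)c1C | target

## Step count and least certain steps

Total step count: 7. Longest linear sequence: 6 steps (steps 1, 2, 3, 4, 6, 7); step 5 is a one-step branch.

**Step 6 (key step).** The cycloaddition may be slower than the thermal decay of the diene, through desilylation by traces of moisture, O-to-C silyl migration or oligomerization. The cause is that the aroyloxy group is a weaker donor than a silyloxy group, and the β-methyl of the ynoate both hinders and deactivates the dienophile. A second concern is aromatization of 11 during prolonged heating by loss of silanol instead of methanol, which would leave O2' methylated.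

Fallback: ring B is taken from 1 and the cycloaddition is abandoned. Saponification of 1 (aqueous KOH, then cold acid) should give 2,4-dihydroxy-3,6-dimethylbenzoic acid F1. Alkylation of its carboxylate (PhCH2Br, KHCO3, DMF) should give benzyl 2,4-dihydroxy-3,6-dimethylbenzoate F2. Acylation of F2 with 5 and pyridine should go to O4', because O2' is hydrogen-bonded to the ester and flanked on both sides. The sequence sets out from 1 and 5 and returns to the route at 13.

**Step 4.** Several side processes compete with γ-deprotonation: lateral deprotonation of the C6 methyl of ring A (ortho to the C7 carbonyl), acyl transfer from the enol ester to the amide base or to the dienolate, and silylation on carbon in place of oxygen. Hydrolysis of the ketene acetal on isolation is a further risk.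

Fallback: the acyl group is introduced after ring B exists, and the diene carries a silyloxy group instead. Silylation of 4 (Me3SiCl, Et3N) should give methyl 2-methyl-3-(trimethylsilyloxy)but-2-enoate F3. LiN(iPr)2 and then Me3SiCl should give 1-methoxy-2-methyl-1,3-bis(trimethylsilyloxy)buta-1,3-diene F4. Heating F4 with 10 and a dilute acid work-up should give benzyl 2,4-dihydroxy-3,6-dimethylbenzoate F2, which is acylated at O4' with 5 and pyridine. The sequence sets out from 4 and 10 and returns at 13.

**Step 3.** Acylation may take place at C2 of the enolate instead of oxygen, acyl transfer from the hindered chloride may be too slow, or DMAP may induce O-to-C acyl migration in the product.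

Fallback: the enolate is released without a metal or ammonium counter-ion bound to oxygen, and the acyl donor is made smaller. Acid 3 with cyanuric fluoride and pyridine should give 2,4-dimethoxy-3,6-dimethylbenzoyl fluoride F5. Treatment of the silyl enol ether F3 (from 4, as above) with F5 and catalytic Bu4NF should give the enol ester by fluoride-catalysed O-acylation, the fluoride being regenerated as the silyl group leaves. The sequence sets out from 3 and 4 and returns at 6.

**Step 2.** Hydrolysis of the di-ortho-substituted ester may stay incomplete under conditions that already begin to cleave aryl methyl ethers, and the electron-rich acid may lose CO2 on acidification.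

Fallback: a redox detour that avoids attack of hydroxide at the hindered carbonyl. Reduction of 2 with LiAlH4 should give (2,4-dimethoxy-3,6-dimethylphenyl)methanol F6. Oxidation with MnO2 should give 2,4-dimethoxy-3,6-dimethylbenzaldehyde F7. Pinnick oxidation (NaClO2, NaH2PO4, 2-methylbut-2-ene) should then give the acid. The sequence sets out from 2 and returns at 3.

## Further compounds

F1 | step 6 | 2,4-dihydroxy-3,6-dimethylbenzoic acid | Cc1cc(O)c(C)c(O)c1C(=O)O
F2 | step 6 | benzyl 2,4-dihydroxy-3,6-dimethylbenzoate | Cc1cc(O)c(C)c(O)c1C(=O)OCc1ccccc1
F3 | step 4 | methyl 2-methyl-3-(trimethylsilyloxy)but-2-enoate (mixture of geometric isomers) | COC(=O)C(C)=C(C)O[Si](C)(C)C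
F4 | step 4 | 1-methoxy-2-methyl-1,3-bis(trimethylsilyloxy)buta-1,3-diene (ketene acetal geometry not defined) | C=C(O[Si](C)(C)C)C(C)=C(OC)O[Si](C)(C)C
F5 | step 3 | 2,4-dimethoxy-3,6-dimethylbenzoyl fluoride | FC(=O)c1c(C)cc(OC)c(C)c1OC
F6 | step 2 | (2,4-dimethoxy-3,6-dimethylphenyl)methanol | OCc1c(C)cc(OC)c(C)c1OC
F7 | step 2 | 2,4-dimethoxy-3,6-dimethylbenzaldehyde | O=Cc1c(C)cc(OC)c(C)c1OC
A1 | alternative 1 | benzyl trans-4-hydroxy-3,6-dimethyl-2-oxocyclohex-3-ene-1-carboxylate (racemic, one enantiomer drawn) | C[C@H]1CC(O)=C(C)C(=O)[C@@H]1C(=O)OCc1ccccc1
A2 | alternative 1 | dibenzyl malonate | O=C(CC(=O)OCc1ccccc1)OCc1ccccc1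
A3 | alternative 1 | (E)-hex-4-en-3-one | CCC(=O)/C=C/C
A4 | alternative 2 | benzyl 2-(benzyloxy)-4-(2,4-dihydroxy-3,6-dimethylbenzoyloxy)-3,6-dimethylbenzoate | Cc1cc(O)c(C)c(O)c1C(=O)Oc1cc(C)c(C(=O)OCc2ccccc2)c(OCc2ccccc2)c1C
A5 | alternative 2 | 2,2-dimethyl-6-(3,5-dioxohexan-2-yl)-4H-1,3-dioxin-4-one (racemic) | CC(=O)CC(=O)C(C)C1=CC(=O)OC(C)(C)O1
A6 | alternative 2 | benzyl 2-(benzyloxy)-4-hydroxy-3,6-dimethylbenzoate | Cc1cc(O)c(C)c(OCc2ccccc2)c1C(=O)OCc1ccccc1
A7 | alternative 2 | benzyl 2-(benzyloxy)-4-[(2,4-dimethoxy-3,6-dimethylbenzoyl)oxy]-3,6-dimethylbenzoate | COc1cc(C)c(C(=O)Oc2cc(C)c(C(=O)OCc3ccccc3)c(OCc3ccccc3)c2C)c(OC)c1C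
A8 | alternative 3 | benzyl 2'-O-benzylbarbatate (benzyl 2-(benzyloxy)-4-[(2-hydroxy-4-methoxy-3,6-dimethylbenzoyl)oxy]-3,6-dimethylbenzoate) | COc1cc(C)c(C(=O)Oc2cc(C)c(C(=O)OCc3ccccc3)c(OCc3ccccc3)c2C)c(O)c1C
A9 | alternative 3 | benzyl 2-(benzyloxy)-4-{[(2E)-5-diazo-3-methyl-4-oxopent-2-enoyl]oxy}-3,6-dimethylbenzoate | [N-]=[N+]=CC(=O)/C(C)=C/C(=O)Oc1cc(C)c(C(=O)OCc2ccccc2)c(OCc2ccccc2)c1C
A10 | alternative 3 | 1-methoxyprop-1-yne | COC#CC
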